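**Strategy.** Ring A (C1–C6) is read as a dearomatised 4‑oxy‑3,5‑dimethylbenzoyl unit. C6 is the ipso carbon, and its acyl carbon becomes pyrone ring B. C2 and C4 keep the meta methyls and C3 keeps the para oxygen. The trans C1‑alkenyl/C6‑methyl pair is what a nucleophile and an electrophile leave when added across the ortho–ipso bond. One operation therefore joins the C7–C10 alkenyllithium to C1 of a 4‑methoxy‑3,5‑dimethylphenyl oxazoline and methylates C6, setting both stereocentres under an (S)‑tert‑leucinol auxiliary. The resulting 3‑methoxy diene is oxidised to the epoxide, the oxazoline is turned into the methoxypyrone, and C10 is oxidised last.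

Key step: step 8

**Conventions and assumptions**

- Numbering: ring A is C1 (CH carrying the side chain), C2 and C3 (epoxide carbons, C2 methylated), C4=C5 (C4 methylated) and C6 (quaternary, carrying ring B). The chain is C7 (methylated alkene carbon), C8, C9 (methyl stereocentre) and C10 (ketone). The face of ring A that carries the C1 alkenyl group is called the upper face.
- Assumption: the nitrogen‑bound lithium reagent is taken to be delivered to the ortho carbon on the nitrogen side, from the face opposite the tert‑butyl group. On this model the (S)‑auxiliary gives the C1/C6 configuration of the target.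
- Design remarks: the propargylic alcohol must be the (S)‑enantiomer so that C9 emerges (R). The C10 carbinol configuration is irrelevant because C10 ends as a ketone. The inexpensive oxazoline 5 is used in excess over the alkenyllithium.

**Route**

Step 1
Reactants: 1 4‑hydroxy‑3,5‑dimethylbenzonitrile; 2 iodomethane
Product: 3 4‑methoxy‑3,5‑dimethylbenzonitrile
Conditions: K2CO3, DMF, 40 °C
Reagents that add atoms: iodomethane 2, CI
Why: Williamson ether synthesis of an acidic cyanophenol, which has no other nucleophilic site.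

Step 2
Reactants: 3 4‑methoxy‑3,5‑dimethylbenzonitrile; 4 (S)‑tert‑leucinol
Product: 5 (S)‑4‑tert‑butyl‑2‑(4‑methoxy‑3,5‑dimethylphenyl)‑4,5‑dihydrooxazole
Conditions: ZnCl2 (10 mol %), PhCl, reflux
Reagents that add atoms: (S)‑tert‑leucinol 4, CC(C)(C)[C@H](N)CO
Why: Zinc‑catalysed condensation of a nitrile with a 1,2‑amino alcohol (Witte–Seeliger oxazoline synthesis) releases ammonia and does not touch the stereocentre of the amino alcohol.

Step 3
Reactants: 6 pent‑3‑yn‑2‑one
Product: 7 (S)‑pent‑3‑yn‑2‑ol
Conditions: Ru[(S,S)‑TsDPEN](p‑cymene) (1 mol %), i‑PrOH, rt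
Reagents that add atoms: none
Why: Noyori asymmetric transfer hydrogenation of an alkynyl methyl ketone, in which the (S,S)‑catalyst should give the (S)‑propargylic alcohol from which C9 is later derived.

Step 4
Reactants: 7 (S)‑pent‑3‑yn‑2‑ol
Product: 8 (S)‑pent‑3‑yn‑2‑yl methanesulfonate
Conditions: MsCl, Et3N, CH2Cl2, −78 → 0 °C
Reagents that add atoms: methanesulfonyl chloride, CS(=O)(=O)Cl
Why: O‑Sulfonylation of the alcohol, which proceeds with retention because the C–O bond is not broken.

Step 5
Reactants: 8 (S)‑pent‑3‑yn‑2‑yl methanesulfonate; 9 propanal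
Product: 11 (3S,4R)‑4‑methylhept‑5‑yn‑3‑ol, via allenylzinc mesylate 10 (not isolated)
Conditions: Pd(OAc)2 (5 mol %), PPh3 (5 mol %), Et2Zn (3 equiv), THF, −78 → −20 °C
Reagents that add atoms: propanal 9, CCC=O
Why: Marshall propargylation, in which zerovalent palladium displaces the mesylate anti, transmetallation gives allenylzinc 10, and its cyclic SE2' addition to propanal gives the anti homopropargylic alcohol with net inversion at the former carbinol carbon, so that C9 is set (R) by chirality transfer and C10 (S) by the chair‑like transition state (a minor syn isomer differs only at C10, which is oxidised in step 18).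

Step 6
Reactants: 11 (3S,4R)‑4‑methylhept‑5‑yn‑3‑ol
Product: 12 (3S,4R)‑3‑(tert‑butyldimethylsilyloxy)‑4‑methylhept‑5‑yne
Conditions: TBSCl, imidazole, DMF, rt
Reagents that add atoms: tert‑butyldimethylsilyl chloride, CC(C)(C)[Si](C)(C)Cl
Why: Silylation of the secondary alcohol gives an ether that tolerates t‑BuLi and every later step up to fluoride.

Step 7
Reactants: 12 (3S,4R)‑3‑(tert‑butyldimethylsilyloxy)‑4‑methylhept‑5‑yne
Product: 14 (3S,4R,5E)‑3‑(tert‑butyldimethylsilyloxy)‑6‑iodo‑4‑methylhept‑5‑ene, via alkenylzirconocene chloride 13 (not isolated)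
Conditions: Cp2Zr(H)Cl (2.5 equiv), THF, 50 °C; I2, 0 °C
Reagents that add atoms: iodine, II
Why: Hydrozirconation–iodination, in which syn addition of Zr–H places zirconium (after equilibration with excess reagent) on the less hindered methyl‑bearing alkyne carbon and iodinolysis with retention gives the E iodide.

Step 8
Reactants: 14 (3S,4R,5E)‑3‑(tert‑butyldimethylsilyloxy)‑6‑iodo‑4‑methylhept‑5‑ene; 5 (S)‑4‑tert‑butyl‑2‑(4‑methoxy‑3,5‑dimethylphenyl)‑4,5‑dihydrooxazole; 2 iodomethane
Product: 17 dearomatised 3‑methoxy‑2,4‑diene oxazoline (C1 alkenyl and C6 oxazoline on the upper face; C6 methyl on the lower face), via alkenyllithium 15 (not isolated), via lithium aza‑enolate 16 (not isolated)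
Conditions: 14, t‑BuLi (2.0 equiv), Et2O, −78 °C; 5 (1.5 equiv), THF, DMPU (4 equiv), −78 → −40 °C; MeI (3 equiv), −78 → −20 °C
Reagents that add atoms: oxazoline 5, COc1c(C)cc(cc1C)C1=N[C@@H](C(C)(C)C)CO1; iodomethane 2, CI
Why: Proposed new method: alkenyllithium 15 (formed from 14 by lithium–iodine exchange with retention of the E geometry) binds the oxazoline nitrogen of 5 and adds in conjugate fashion through the ring to the ortho carbon on the nitrogen side (C1), giving lithium aza‑enolate 16 delocalised over C6 and the C2–C5 diene, which iodomethane alkylates at C6 to restore the C=N bond. The closest known reaction types are the tandem organolithium addition–alkylation of chiral naphthyl oxazolines and dearomatising conjugate additions of organolithiums to benzene rings whose acyl group is activated by a bulky aluminium aryloxide or whose ring is bound to tricarbonylchromium; no ring is closed. C1 is controlled by the tert‑butyl group, which keeps the nitrogen‑bound lithium reagent on the opposite face of the coplanar aryl–oxazoline unit, and because the arene is symmetric about its C3–C6 axis either ortho carbon leads to the same product. C6 is controlled by C1, since iodomethane enters the aza‑enolate anti to the new pseudoaxial alkenyl group, leaving methyl trans and the acyl carbon cis to it. The step needs addition to win over ortho‑deprotonation and over attack elsewhere: an sp2 lithium reagent is a poor kinetic base and DMPU raises its nucleophilicity, the para carbon C3 is blocked by the methoxy group and C2/C4 by methyls, and the methoxy group, twisted out of the ring plane by its two flanking methyls, cannot deactivate the ring by resonance.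

Step 9
Reactants: 17 dearomatised 3‑methoxy‑2,4‑diene oxazoline
Product: 19 C2‑hydroxy C3‑enone (C2 hydroxyl on the lower face), via methoxy epoxide 18 (not isolated)
Conditions: dimethyldioxirane (1.0 equiv), acetone–CH2Cl2, −78 °C; H2O, SiO2, 0 °C
Reagents that add atoms: dimethyldioxirane, CC1(C)OO1; water, O
Why: Rubottom‑type oxidation, in which the tetrasubstituted enol ether bond C2=C3 is far more electron‑rich than C4=C5 or C7=C8 and is epoxidised on the face opposite the neighbouring pseudoaxial C1 alkenyl group (setting C2), and hydrolytic opening of the methoxy epoxide leaves the tertiary alcohol next to the C3 enone.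

Step 10
Reactants: 19 C2‑hydroxy C3‑enone
Product: 20 trans‑C2,C3‑diol (C2 hydroxyl lower face; C3 hydroxyl upper face)
Conditions: Me4NBH(OAc)3, MeCN–AcOH, −30 → 0 °C
Reagents that add atoms: none
Why: Hydroxyl‑directed reduction (Saksena–Evans), in which the C2 hydroxyl binds boron and delivers hydride to the lower face of the C3 carbonyl, so that the new hydroxyl ends trans to the C2 hydroxyl.

Step 11
Reactants: 20 trans‑C2,C3‑diol
Product: 22 C2–C3 epoxide oxazoline (epoxide oxygen on the lower face), via secondary tosylate 21 (not isolated)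
Conditions: NaH (2.5 equiv), N‑tosylimidazole (1.1 equiv), THF, 0 °C → rt
Reagents that add atoms: none
Why: One‑flask sulfonylation–cyclisation of a trans‑1,2‑diol, in which the less hindered secondary alkoxide is tosylated and the tertiary alkoxide displaces the tosylate from the rear (intramolecular Williamson reaction, 3‑exo‑tet), inverting C3 and placing the epoxide on the face of the C2 oxygen.

Step 12
Reactants: 22 C2–C3 epoxide oxazoline
Product: 25 C6 carbaldehyde, via oxazolinium triflate 23 (not isolated), via oxazolidine 24 (not isolated)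
Conditions: MeOTf, CH2Cl2, 0 °C; NaBH4, THF–MeOH, 0 °C; AcOH–NaOAc buffer (pH 5), THF–H2O, rt
Reagents that add atoms: water, O
Why: Reductive oxazoline‑to‑aldehyde cleavage, in which N‑methylation activates the C=N bond, borohydride stops at the N,O‑acetal and buffered hydrolysis releases the non‑enolisable aldehyde at a pH meant to spare the vinyl epoxide.

Step 13
Reactants: 25 C6 carbaldehyde; 26 methyl 2‑methyl‑3‑oxopentanoate
Product: 28 δ‑hydroxy β‑keto ester (mixture of diastereomers in the new chain), via keto ester dianion 27 (not isolated)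
Conditions: 26, NaH then n‑BuLi, THF, 0 °C; 25, −78 °C
Reagents that add atoms: methyl 2‑methyl‑3‑oxopentanoate 26, CCC(=O)C(C)C(=O)OC
Why: Aldol addition of the γ‑carbon of a β‑keto ester dianion to an aldehyde that cannot enolise, creating stereocentres that are all removed in steps 14 and 15.

Step 14
Reactants: 28 δ‑hydroxy β‑keto ester
Product: 29 β,δ‑diketo ester
Conditions: Dess–Martin periodinane, NaHCO3, CH2Cl2, rt
Reagents that add atoms: none
Why: Dess–Martin oxidation of a β‑hydroxy ketone to the 1,3‑diketone under buffered, non‑acidic conditions that the epoxide and silyl ether tolerate.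

Step 15
Reactants: 29 β,δ‑diketo ester
Product: 30 6‑substituted 4‑hydroxy‑3,5‑dimethyl‑2H‑pyran‑2‑one
Conditions: DBU, toluene, 60 °C
Reagents that add atoms: none
Why: Base‑mediated lactonisation, in which the enol oxygen of the ketone attached to C6 attacks the methyl ester (acyl substitution) and methanol is lost to give ring B as the hydroxypyranone.

Step 16
Reactants: 30 6‑substituted 4‑hydroxy‑3,5‑dimethyl‑2H‑pyran‑2‑one
Product: 31 2‑methoxy‑3,5‑dimethyl‑4H‑pyran‑4‑one with C10 silyl ether
Conditions: MeOTf, 2,6‑di‑tert‑butyl‑4‑methylpyridine, CH2Cl2, 0 °C → rt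
Reagents that add atoms: methyl triflate, COS(=O)(=O)C(F)(F)F
Why: Regioselective O‑methylation, in which the hard electrophile alkylates the neutral hydroxypyranone at its most basic site (the lactone carbonyl oxygen) and the hindered pyridine takes the released proton so that the 4‑pyranone forms without free acid reaching the epoxide.

Step 17
Reactants: 31 2‑methoxy‑4‑pyranone with C10 silyl ether
Product: 32 C10 alcohol
Conditions: Bu4NF, THF, rt
Reagents that add atoms: none
Why: Fluoride‑mediated desilylation, to which the epoxide, the pyranone and both alkenes are inert.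

Step 18
Reactants: 32 C10 alcohol
Product: 33 CNP0336888.3
Conditions: Dess–Martin periodinane, NaHCO3, CH2Cl2, 0 °C
Reagents that add atoms: none
Why: Dess–Martin oxidation under buffered conditions should give the β,γ‑unsaturated ketone without epimerising C9 or moving the C7=C8 bond into conjugation.

**Compound list**

1 | 4‑hydroxy‑3,5‑dimethylbenzonitrile | Cc1cc(C#N)cc(C)c1O | starting material
2 | iodomethane | CI | starting material
3 | 4‑methoxy‑3,5‑dimethylbenzonitrile | COc1c(C)cc(C#N)cc1C | intermediate
4 | (S)‑tert‑leucinol | CC(C)(C)[C@H](N)CO | starting material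
5 | (S)‑4‑tert‑butyl‑2‑(4‑methoxy‑3,5‑dimethylphenyl)‑4,5‑dihydrooxazole | COc1c(C)cc(cc1C)C1=N[C@@H](C(C)(C)C)CO1 | intermediate
6 | pent‑3‑yn‑2‑one | CC#CC(C)=O | starting material
7 | (S)‑pent‑3‑yn‑2‑ol | CC#C[C@H](C)O | intermediate
8 | (S)‑pent‑3‑yn‑2‑yl methanesulfonate | CC#C[C@H](C)OS(C)(=O)=O | intermediate
9 | propanal | CCC=O | starting material
10 | (M)‑penta‑2,3‑dien‑2‑ylzinc methanesulfonate | CC([Zn]OS(C)(=O)=O)=[C@@]=C([H])C | intermediate (not isolated)
11 | (3S,4R)‑4‑methylhept‑5‑yn‑3‑ol (anti) | CC[C@H](O)[C@H](C)C#CC | intermediate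
12 | (3S,4R)‑3‑(tert‑butyldimethylsilyloxy)‑4‑methylhept‑5‑yne | CC[C@H](O[Si](C)(C)C(C)(C)C)[C@H](C)C#CC | intermediate
13 | (E)‑alkenylzirconocene chloride, zirconium on C7 | CC[C@H](O[Si](C)(C)C(C)(C)C)[C@H](C)/C=C(\C)[Zr](Cl)(C1C=CC=C1)C1C=CC=C1 | intermediate (not isolated)
14 | (3S,4R,5E)‑3‑(tert‑butyldimethylsilyloxy)‑6‑iodo‑4‑methylhept‑5‑ene | CC[C@H](O[Si](C)(C)C(C)(C)C)[C@H](C)/C=C(\C)I | intermediate
15 | (E)‑alkenyllithium, lithium on C7 | CC[C@H](O[Si](C)(C)C(C)(C)C)[C@H](C)/C=C(\C)[Li] | intermediate (not isolated)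
16 | lithium aza‑enolate: C1 alkenylated, C6 exocyclic to the N‑lithiated oxazolidine, C2=C3(OMe)–C4=C5 diene | CC[C@H](O[Si](C)(C)C(C)(C)C)[C@H](C)/C=C(\C)[C@H]1C(C)=C(OC)C(C)=CC1=C2OC[C@H](C(C)(C)C)N2[Li] | intermediate (not isolated)
17 | (S)‑4‑tert‑butyl‑2‑(ring A)‑4,5‑dihydrooxazole; ring A = 3‑methoxy‑2,4,6‑trimethylcyclohexa‑2,4‑dien‑6‑yl carrying at C1 the (2E,4R,5S)‑5‑(tert‑butyldimethylsilyloxy)‑4‑methylhept‑2‑en‑2‑yl group; C1 alkenyl and C6 oxazoline upper face, C6 methyl lower face | CC[C@H](O[Si](C)(C)C(C)(C)C)[C@H](C)/C=C(\C)[C@H]1C(C)=C(OC)C(C)=C[C@@]1(C)C2=N[C@@H](C(C)(C)C)CO2 | intermediate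
18 | C2–C3 epoxide of 17 with methoxy retained on C3, epoxide oxygen lower face | CC[C@H](O[Si](C)(C)C(C)(C)C)[C@H](C)/C=C(\C)[C@H]1[C@]2(C)O[C@]2(OC)C(C)=C[C@@]1(C)C3=N[C@@H](C(C)(C)C)CO3 | intermediate (not isolated)
19 | C2‑hydroxy‑C2‑methyl C3‑ketone conjugated with C4=C5; C2 hydroxyl lower face; oxazoline and silyl ether kept | CC[C@H](O[Si](C)(C)C(C)(C)C)[C@H](C)/C=C(\C)[C@H]1[C@](C)(O)C(=O)C(C)=C[C@@]1(C)C2=N[C@@H](C(C)(C)C)CO2 | intermediate
20 | trans‑diol: C2 hydroxyl lower face, C3 hydroxyl upper face | CC[C@H](O[Si](C)(C)C(C)(C)C)[C@H](C)/C=C(\C)[C@H]1[C@](C)(O)[C@@H](O)C(C)=C[C@@]1(C)C2=N[C@@H](C(C)(C)C)CO2 | intermediate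
21 | C3 p‑toluenesulfonate of 20 (upper face), C2 hydroxyl free | CC[C@H](O[Si](C)(C)C(C)(C)C)[C@H](C)/C=C(\C)[C@H]1[C@](C)(O)[C@@H](OS(=O)(=O)c2ccc(C)cc2)C(C)=C[C@@]1(C)C3=N[C@@H](C(C)(C)C)CO3 | intermediate (not isolated)
22 | C2–C3 epoxide (oxygen lower face, C2 methyl upper face) with C4=C5 alkene, C6 oxazoline and C10 silyl ether | CC[C@H](O[Si](C)(C)C(C)(C)C)[C@H](C)/C=C(\C)[C@H]1[C@]2(C)O[C@@H]2C(C)=C[C@@]1(C)C3=N[C@@H](C(C)(C)C)CO3 | intermediate
23 | N‑methyloxazolinium triflate of 22 | CC[C@H](O[Si](C)(C)C(C)(C)C)[C@H](C)/C=C(\C)[C@H]1[C@]2(C)O[C@@H]2C(C)=C[C@@]1(C)C3=[N+](C)[C@@H](C(C)(C)C)CO3.[O-]S(=O)(=O)C(F)(F)F | intermediate (not isolated)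
24 | N‑methyloxazolidine (both epimers at the new N,O‑acetal carbon) | CC[C@H](O[Si](C)(C)C(C)(C)C)[C@H](C)/C=C(\C)[C@H]1[C@]2(C)O[C@@H]2C(C)=C[C@@]1(C)C3N(C)[C@@H](C(C)(C)C)CO3 | intermediate (not isolated)
25 | C6 carbaldehyde (formyl upper face, C6 methyl lower face) with epoxide and C10 silyl ether | CC[C@H](O[Si](C)(C)C(C)(C)C)[C@H](C)/C=C(\C)[C@H]1[C@]2(C)O[C@@H]2C(C)=C[C@@]1(C)C=O | intermediate
26 | methyl 2‑methyl‑3‑oxopentanoate | CCC(=O)C(C)C(=O)OC | starting material
27 | sodium lithium dianion of 26 | CC=C([O-])C(C)=C([O-])OC.[Na+].[Li+] | intermediate (not isolated)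
28 | methyl 5‑hydroxy‑2,4‑dimethyl‑3‑oxopentanoate carrying ring A (C6) on C5, diastereomer mixture in the new chain | CC[C@H](O[Si](C)(C)C(C)(C)C)[C@H](C)/C=C(\C)[C@H]1[C@]2(C)O[C@@H]2C(C)=C[C@@]1(C)C(O)C(C)C(=O)C(C)C(=O)OC | intermediate
29 | methyl 2,4‑dimethyl‑3,5‑dioxopentanoate carrying ring A (C6) on C5 | CC[C@H](O[Si](C)(C)C(C)(C)C)[C@H](C)/C=C(\C)[C@H]1[C@]2(C)O[C@@H]2C(C)=C[C@@]1(C)C(=O)C(C)C(=O)C(C)C(=O)OC | intermediate
30 | 4‑hydroxy‑3,5‑dimethyl‑2H‑pyran‑2‑one attached through its C6 to C6 of ring A | CC[C@H](O[Si](C)(C)C(C)(C)C)[C@H](C)/C=C(\C)[C@H]1[C@]2(C)O[C@@H]2C(C)=C[C@@]1(C)C3=C(C)C(O)=C(C)C(=O)O3 | intermediate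
31 | 2‑methoxy‑3,5‑dimethyl‑4H‑pyran‑4‑one attached through its C6 to C6 of ring A, C10 silyl ether | CC[C@H](O[Si](C)(C)C(C)(C)C)[C@H](C)/C=C(\C)[C@H]1[C@]2(C)O[C@@H]2C(C)=C[C@@]1(C)c1oc(OC)c(C)c(=O)c1C | intermediate
32 | C10 (S)‑alcohol of the target skeleton | CC[C@H](O)[C@H](C)/C=C(\C)[C@H]1[C@]2(C)O[C@@H]2C(C)=C[C@@]1(C)c1oc(OC)c(C)c(=O)c1C | intermediate
33 | CNP0336888.3 | CCC(=O)[C@H](C)/C=C(\C)[C@H]1[C@]2(C)O[C@@H]2C(C)=C[C@@]1(C)c1oc(OC)c(C)c(=O)c1C | target

**Step count**

Total: 18 steps. Longest linear sequence: 16 steps (steps 3–18, from pent‑3‑yn‑2‑one 6).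

**Steps most likely to fail**

1. Step 8 (proposed new method). The alkenyllithium may deprotonate an ortho C–H of 5, or may not add at all to a benzene ring that is not otherwise activated, so that no dearomatised product forms. The fallback uses known chemistry, sets out from 5 and returns at 17. Oxazoline 5 is heated with Cr(CO)6 (Bu2O–THF, reflux) to give its tricarbonylchromium complex F1. Carbon nucleophiles, alkenyllithiums included, are known to add to such complexes at the ortho carbon on the face away from the metal, with the auxiliary choosing the ortho carbon by the same nitrogen‑side, anti‑to‑tert‑butyl delivery. Alkenyllithium 15 is therefore added at −78 °C, the anionic cyclohexadienyl complex is protonated with CF3CO2H, and the metal is released under CO. This should give the C6‑unmethylated cyclohexadiene F2 as double‑bond isomers with C1 fixed. LiN(i‑Pr)2 (THF, −78 °C) should regenerate aza‑enolate 16 from every isomer, and iodomethane 2 then gives 17.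

2. Step 12. The vinyl epoxide may open, or the crowded N,O‑acetal may resist hydrolysis, during the mildly acidic release of the aldehyde. The fallback sets out from 22 and returns at 25 without any acid. Oxazolinium salt 23 is hydrolysed in wet THF at neutral pH (NaHCO3) to the 2‑(methylamino)alkyl ester F3. This ester is reduced with (i‑Bu)2AlH (CH2Cl2, −78 °C) to the neopentyl alcohol F4, which Dess–Martin periodinane oxidises to 25.

3. Step 16. Methylation may occur at the wrong oxygen, giving the 4‑methoxy‑2‑pyranone, or the acid set free by methylation may open the epoxide. The fallback sets out from 29 and returns at 31, by‑passing 30. It is an Appel‑type cyclodehydration of the diketo methyl ester (PPh3, CCl4, Et3N, THF). The enol of the ketone attached to C6 is activated as an oxyphosphonium and displaced by the ester carbonyl oxygen, so the ester methoxy group is kept and no methylating agent is needed.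

**Further compounds**

F1 | step 8 | tricarbonyl[η6‑(S)‑4‑tert‑butyl‑2‑(4‑methoxy‑3,5‑dimethylphenyl)‑4,5‑dihydrooxazole]chromium | COc1c(C)cc(cc1C)C1=N[C@@H](C(C)(C)C)CO1.[Cr].[C-]#[O+].[C-]#[O+].[C-]#[O+]
F2 | step 8 | C6‑unmethylated analogue of 17 (C6–H, drawn as the 2,4‑diene isomer; C1 as in 17) | CC[C@H](O[Si](C)(C)C(C)(C)C)[C@H](C)/C=C(\C)[C@H]1C(C)=C(OC)C(C)=CC1C2=N[C@@H](C(C)(C)C)CO2
F3 | step 12 | (S)‑3,3‑dimethyl‑2‑(methylamino)butyl ester of the ring A C6 carboxylic acid (epoxide and silyl ether as in 22) | CC[C@H](O[Si](C)(C)C(C)(C)C)[C@H](C)/C=C(\C)[C@H]1[C@]2(C)O[C@@H]2C(C)=C[C@@]1(C)C(=O)OC[C@@H](NC)C(C)(C)C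
F4 | step 12 | C6 hydroxymethyl compound (primary alcohol corresponding to 25) | CC[C@H](O[Si](C)(C)C(C)(C)C)[C@H](C)/C=C(\C)[C@H]1[C@]2(C)O[C@@H]2C(C)=C[C@@]1(C)CO
F0 | step 16 | none | none
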